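## The problem

Atoms are numbered as in the indene skeleton of the target **34** (C1 CHMe, C2=C3 with ethyl on C3, C4 with methyl and carboxyl, C5 with ethyl and the phenyldienyl group, C6=C7 with methyl on C7, ring fusion C3a/C7a).

- Compound **34** is a trans-fused 3a,4,5,7a-tetrahydro-1H-indene with five stereocentres: C1, C3a and C7a on the cyclopentene, and the adjacent quaternary carbons C4 and C5 on the cyclohexene.
- Each ring holds one trisubstituted alkene, so neither ring can come from an aromatic precursor by simple reduction.
- On the five-membered ring the C1 methyl, the C7 arm on C7a and the C4 arm on C3a are all trans. C7a can therefore control C1 by thermodynamic protonation, and the trans fusion decides the face on which the six-membered ring closes.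
- The vicinal quaternary pair C4/C5 has no hydrogen to equilibrate and must be set by stereospecific C–C bond formation.
- The free acid is γ,δ-unsaturated toward three alkenes and cyclises under strong acid. The (E,E)-phenyldiene does not survive hydrogenation, dissolving metal or strong electrophiles, so it must arrive late.
- The feature that opens the route is the cyclopentene. C3 lies between the alkene CH (C2) and C3a and can be a carbonyl carbon. C1 and C2 can be the carbons of a terminal alkyne, and C3a and C7a the carbons of an (E)-alkene. The C1 methyl can be the propargylic CH2 of an ether whose oxygen sits on C7.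
- The five-membered ring is thus the cyclopentenone of an intramolecular Pauson–Khand reaction of an allyl propargyl ether, with the C7 carbinol centre of the tether directing the alkene face.

## Retrosynthesis

**C4–CH3 (34 ⇒ 32).** The ring-contracting rearrangement chosen below can bring C5 to C4 only on the face syn to H3a. That leaves the former lactone carbonyl axial, where **34** has its methyl group. A methyl already on C4 would therefore end up equatorial and give the C4 epimer. C4 is therefore carried as CH through the rearrangement and methylated last. In the planar enediolate of **32** the equatorial approach would pass between both substituents of the neighbouring quaternary C5, while the axial approach is anti to the pseudo-axial dienyl group. The precursor **32** has one quaternary centre fewer. The forward step must be a small-electrophile alkylation of a hindered carboxylate.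

**C4–C5 (32 ⇒ 29).** Cutting C4–C5 and rejoining C7 to the carboxyl oxygen gives the δ-lactone **29**, the substrate of an ester-enolate Claisen ring contraction. Closures at C5–C6 or C6=C7 would require the congested C4–C5 bond to exist already in an open chain. Here it forms inside a six-membered ring with a fixed enolate geometry. In **29** C5 is no longer a stereocentre: its configuration is stored in the C7 carbinol centre and in the Z geometry of the C5=C6 alkene. The forward reaction needs the trienyl group axial on C7 (trans to H7a) so that it reaches C4 across the H3a face in a boat-like array.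

**Lactone C–O and C7–C6 (29 ⇒ 28 ⇒ 17 + 25).** Opening the lactone gives the hydroxy ester **28**. Cutting C7–C6 gives methyl ketone **17** and the stereodefined trienyl iodide **25**. Adding the alkenyl group to the methyl ketone, and not a methyl group to an alkenyl ketone, is the order that the cycloaddition leaves open, because C7 carries its methyl from the start. The open transition-state model (largest α-branch, the C3a arm, anti to the nucleophile) predicts the epimer with the trienyl group trans to H7a, which is the one the rearrangement needs. The forward step must add to an enolisable, α-branched ketone in the presence of an ester.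

**Trienyl fragment (25 ⇒ 24 ⇒ 19 + 22).** The Z trisubstituted alkene is cut between C5 and the dienyl carbon. Bromoboration of **20** gives **22** with bromine and boron cis. The dienyl half comes from enyne **19** (from **18**) by syn methylalumination via **23**. Coupling at C–Br with retention gives **24**, and iodinolysis with retention gives **25**. This places the dienyl group cis to the future C7.

**C3–ethyl, C1–H and the C7 oxidation level (17 ⇒ 16 ⇒ 14 ⇒ 12 ⇒ 11).** The ethyl group is cut at an enol triflate (**14**), which is the trapped enolate of a dissolving-metal reduction of enone **12**. One operation thus fixes C1 (methyl trans to the C7 arm) and the position of the C2=C3 alkene. The carbinol of **11** is masked for that step as the silyl ether **12** and later oxidised (**16** ⇒ **17**). Adding ethyl to a C3 ketone and dehydrating would give no regiocontrol.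

**The C1 methyl (11 ⇒ 9).** Rejoining the C1 methyl carbon to the oxygen on C7 gives the bicyclic γ-alkoxy enone **9**. In the forward direction a two-electron reduction of the enone expels the alkoxide. The tether thus disappears into a methyl group and a hydroxyl, both of which the target needs.

**Three bonds of the cyclopentenone (9 ⇒ 7).** C1–C7a, C3–C3a and C2–C3 are cut together, leading to the 1,6-enyne **7**. The precursor is acyclic with one stereocentre. The forward reaction must transmit the E geometry to the trans C3a/C7a relationship and let the tether methyl choose the face. With CH2 in place of CHMe at C4 there is no second allylic stereocentre to interfere.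

**Ether and alkene of the enyne (7 ⇒ 6 + 3; 6 ⇒ 4 + 5; 3 ⇒ 1 + 2).** The propargyl ether is cut at oxygen, and the E alkene by cross-metathesis into **4** and **5**. Etherification must avoid alkoxide base: a δ-oxy-β,γ-unsaturated ester would conjugate or undergo 1,4-elimination. The propargyl group is therefore delivered as the imidate **3** under acid catalysis.

## Roads not taken

**Alternative 1:** The cut is a cyclobutane fused across C4–C5. A preformed hydrindenone with a C6 carbonyl and a tetrasubstituted C4=C5 alkene would be irradiated with a ketene acetal to give the cis-fused cyclobutanone acetal A1.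

- Merits: both quaternary carbons form in one step, their methyl and ethyl groups are necessarily cis as required, and the two new carbons are at levels suited to the carboxyl and the first dienyl carbon.
- Weak points: a fully substituted enone is a slow (2+2) partner, and facial control must come from the remote ring fusion. The cyclobutane must afterwards be cleaved between the acetal carbon and CH2, C6 deoxygenated to the C6=C7 alkene, and the diene built from a neopentyl position. The bicyclic enone with its three ring stereocentres still has to be made.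
- Comparison: for C4 and C5 this road is better, since the chosen plan needs a rearrangement plus a separate methylation. The chosen plan sets against it that both of its steps draw on centres already fixed, that the dienyl group arrives complete, and that its key step builds the five-membered ring that this alternative presupposes.

**Alternative 2:** The cuts are C3–C3a and C1–C7a on a six-membered ring made first. A cross-conjugated cyclohexadienone with the C4 quaternary centre and a chiral amide would take up an alkenylcopper reagent at C3a anti to the amide, and the enolate would be trapped at C7a by an aldehyde to give A2.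

- Merits: three components in one flask, absolute configuration at C4 from an auxiliary at the outset, and trans C3a/C7a from the addition–aldol sequence.
- Weak points: the dienyl group at C5 would have to be added intermolecularly to a β-ethyl enone next to the quaternary C4. C7 and C6=C7 need a carbonyl transposition. The five-membered ring closes only later, with C1 set from a carbinol of undefined configuration. The amide must be hydrolysed beside a quaternary carbon.
- Comparison: this road fixes C4 earlier and more securely than the late methylation of the chosen plan. The chosen plan offers an intramolecular C4–C5 bond formation with chirality transfer and needs no auxiliary.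

**Alternative 3:** The cut is C7–C7a. A C1=C7a cyclopentene would be hydroborated anti to the C3a substituent, and the secondary alkylborane coupled intramolecularly (B-alkyl Suzuki–Miyaura reaction) with a Z-alkenyl iodide on the C3a side chain to give A3.

- Merits: C1 and C7a are set together by syn addition, the trans fusion, the C7 methyl and the C6=C7 alkene appear in the same step, and the conditions are mild.
- Weak points: a secondary ring-bound alkylborane transmetalates slowly and must do so with retention, while β-hydride elimination competes. The alkene to be hydroborated is hindered by the C3a arm. The adjacent quaternary carbons C4 and C5 must already exist in an open chain. A3 still lacks the C2=C3 alkene, the C3 ethyl group and the diene.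
- Comparison: for the cyclopentane stereocentres this closure is at least as good as cycloaddition plus reduction. The chosen plan sets against it that its hardest bond, C4–C5, forms inside a lactone, and that C3 emerges as the ketone needed for the ethyl-bearing alkene.

Key step: step 4

Assumption: in the cycloaddition the allylic methyl of the tether is taken to occupy the convex face (cis to the ring-fusion hydrogen), the usual outcome for allylic substituents in 1,6-enyne cyclocarbonylations, so that the (S)-alcohol gives the required C3a/C7a configuration.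

Step 1
Reactants: 1 prop-2-yn-1-ol; 2 trichloroacetonitrile
Product: 3 prop-2-yn-1-yl 2,2,2-trichloroacetimidate
Conditions: DBU (0.1 equiv), CH2Cl2, 0 °C
Reagents that add atoms: none
Why: Base-catalysed addition of an alcohol to trichloroacetonitrile (imidate formation) gives a propargyl donor that alkylates under acid catalysis, which step 3 needs.

Step 2
Reactants: 4 (2S)-but-3-en-2-ol; 5 tert-butyl but-3-enoate
Product: 6 tert-butyl (3E,5S)-5-hydroxyhex-3-enoate
Conditions: second-generation Grubbs catalyst (3 mol %), 1,4-benzoquinone (10 mol %), 5 in excess, CH2Cl2, 40 °C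
Reagents that add atoms: none
Why: Olefin cross-metathesis of a secondary allylic alcohol with a monosubstituted β,γ-unsaturated ester should give the E alkene as the thermodynamic product without touching the carbinol centre; benzoquinone suppresses hydride-mediated alkene migration.

Step 3
Reactants: 6 tert-butyl (3E,5S)-5-hydroxyhex-3-enoate; 3 prop-2-yn-1-yl 2,2,2-trichloroacetimidate
Product: 7 tert-butyl (3E,5S)-5-(prop-2-yn-1-yloxy)hex-3-enoate
Conditions: TfOH (5 mol %), CH2Cl2–cyclohexane, 0 → 23 °C
Reagents that add atoms: none
Why: Acid-catalysed O-alkylation with a trichloroacetimidate occurs at oxygen with retention at C5 and avoids the dienolate chemistry (conjugation, 1,4-elimination) that alkoxide bases would cause in a δ-oxy-β,γ-unsaturated ester.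

Step 4
Reactants: 7 tert-butyl (3E,5S)-5-(prop-2-yn-1-yloxy)hex-3-enoate
Product: 9 tert-butyl 2-[(1S,6R,6aR)-1-methyl-5-oxo-3,5,6,6a-tetrahydro-1H-cyclopenta[c]furan-6-yl]acetate, via alkyne–Co2(CO)6 complex 8 (not isolated)
Conditions: Co2(CO)8 (1.1 equiv), CH2Cl2, 23 °C; then N-methylmorpholine N-oxide (8 equiv), 0 → 23 °C
Reagents that add atoms: dicobalt octacarbonyl, O=C=[Co](=C=O)(=C=O)(=C=O)[Co](=C=O)(=C=O)(=C=O)=C=O
Why: The alkyne forms complex 8; the N-oxide removes a CO ligand, the tethered alkene inserts into the Co–C bond at the internal alkyne carbon (C1–C7a), CO inserts, and reductive elimination closes C3–C3a and C2–C3 (intramolecular Pauson–Khand reaction; closest known type: allyl propargyl ethers with 1,2-disubstituted alkenes). The tetrahydrofuran closes by 5-exo insertion of the alkene onto the alkyne carbon and the cyclopentenone by the carbonylative (2+2+1) closure of the cobaltacycle. Insertion is suprafacial, so the E geometry of 7 becomes the trans relationship of the C7 and C4 arms at C7a and C3a. The alkene face is chosen by the carbinol centre of the tether, whose methyl group takes the convex side, cis to the C7a hydrogen; with the (S) centre this gives the (6R,6aR) configuration. Regiochemistry is fixed, since the terminal alkyne carbon can only end up next to the new carbonyl and the tether decides which alkene carbon bonds to the alkyne. The step needs facial selectivity and tolerance of the β,γ-unsaturated ester: with CH2 at C4 the tether methyl is the only directing element, and the neutral N-oxide conditions do not enolise the ester.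

Step 5
Reactants: 9 tert-butyl 2-[(1S,6R,6aR)-1-methyl-5-oxo-3,5,6,6a-tetrahydro-1H-cyclopenta[c]furan-6-yl]acetate
Product: 11 tert-butyl 2-[(1R,5R)-5-[(1S)-1-hydroxyethyl]-4-methyl-2-oxocyclopent-3-en-1-yl]acetate, via exocyclic methylene ketone 10 (not isolated)
Conditions: SmI2 (2.5 equiv), THF–MeOH, −78 °C; then DBU (0.2 equiv), CH2Cl2, 23 °C
Reagents that add atoms: none
Why: SmI2 reduces the enone to a dienolate with expulsion of the γ-alkoxide (vinylogous form of the reductive cleavage of α-alkoxy ketones, known for γ-oxygenated enones and enoates); protonation gives 10 and base moves the alkene into conjugation. The two ring stereocentres are already trans and are not at risk.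

Step 6
Reactants: 11 tert-butyl 2-[(1R,5R)-5-[(1S)-1-hydroxyethyl]-4-methyl-2-oxocyclopent-3-en-1-yl]acetate
Product: 12 tert-butyl 2-[(1R,5R)-4-methyl-2-oxo-5-[(1S)-1-(triethylsilyloxy)ethyl]cyclopent-3-en-1-yl]acetate
Conditions: TESCl, imidazole, CH2Cl2, 0 °C
Reagents that add atoms: chlorotriethylsilane, CC[Si](Cl)(CC)CC
Why: Silyl ether formation masks the hydroxyl, which would otherwise act as a proton source and as a nucleophile toward the triflating agent in step 7.

Step 7
Reactants: 12 tert-butyl 2-[(1R,5R)-4-methyl-2-oxo-5-[(1S)-1-(triethylsilyloxy)ethyl]cyclopent-3-en-1-yl]acetate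
Product: 14 tert-butyl 2-[(1R,4S,5S)-4-methyl-5-[(1S)-1-(triethylsilyloxy)ethyl]-2-(trifluoromethylsulfonyloxy)cyclopent-2-en-1-yl]acetate, via lithium enolate 13 (not isolated)
Conditions: Li (2.2 equiv), t-BuOH (1.0 equiv), NH3–THF, −78 °C; isoprene; NH3 removed; PhNTf2, THF, −78 → 0 °C
Reagents that add atoms: N-phenylbis(trifluoromethanesulfonimide), O=S(=O)(N(c1ccccc1)S(=O)(=O)C(F)(F)F)C(F)(F)F
Why: Dissolving-metal (Birch-type) reduction of the enone protonates the β-carbon to the more stable arrangement, methyl trans to the neighbouring C7 arm, and leaves the regiospecific enolate 13, which is trapped on oxygen (reductive enol triflation). One equivalent of t-BuOH leaves no proton source to equilibrate the enolate, and the tert-butyl ester resists the brief exposure to lithium.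

Step 8
Reactants: 14 tert-butyl 2-[(1R,4S,5S)-4-methyl-5-[(1S)-1-(triethylsilyloxy)ethyl]-2-(trifluoromethylsulfonyloxy)cyclopent-2-en-1-yl]acetate
Product: 16 tert-butyl 2-[(1R,4R,5S)-2-ethyl-5-[(1S)-1-hydroxyethyl]-4-methylcyclopent-2-en-1-yl]acetate, via silyl ether 15 (not isolated)
Conditions: EtMgBr, Fe(acac)3 (5 mol %), THF–NMP, −30 °C; then 1 M HCl, THF, 23 °C
Reagents that add atoms: ethylmagnesium bromide, CC[Mg]Br
Why: Iron-catalysed cross-coupling of an alkenyl triflate with an alkyl Grignard reagent is fast at low temperature, tolerates esters and has no β-hydride problem with ethyl; dilute acid then cleaves the triethylsilyl ether.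

Step 9
Reactants: 16 tert-butyl 2-[(1R,4R,5S)-2-ethyl-5-[(1S)-1-hydroxyethyl]-4-methylcyclopent-2-en-1-yl]acetate
Product: 17 tert-butyl 2-[(1R,4R,5S)-5-acetyl-2-ethyl-4-methylcyclopent-2-en-1-yl]acetate
Conditions: DMP, CH2Cl2, 23 °C
Reagents that add atoms: none
Why: Periodinane oxidation of a secondary alcohol under near-neutral conditions; the α-centre sits in the more stable all-trans arrangement, so epimerisation is not a threat.

Step 10
Reactants: 18 (2E)-3-phenylprop-2-enal
Product: 19 [(1E)-but-1-en-3-yn-1-yl]benzene
Conditions: dimethyl (1-diazo-2-oxopropyl)phosphonate, K2CO3, MeOH, 23 °C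
Reagents that add atoms: dimethyl (1-diazo-2-oxopropyl)phosphonate, CC(=O)C(=[N+]=[N-])P(=O)(OC)OC
Why: Seyferth–Gilbert homologation with the in situ deacylated diazophosphonate converts the aldehyde into the terminal alkyne without touching the E alkene.

Step 11
Reactants: 20 but-1-yne
Product: 22 2-[(1Z)-2-bromobut-1-en-1-yl]-4,4,5,5-tetramethyl-1,3,2-dioxaborolane, via dibromoborane 21 (not isolated)
Conditions: BBr3, CH2Cl2, −78 → 23 °C; then pinacol, 0 °C
Reagents that add atoms: boron tribromide, BrB(Br)Br; pinacol, CC(C)(O)C(C)(C)O
Why: Syn bromoboration of a terminal alkyne puts boron on the terminal and bromine on the internal carbon, cis to each other; exchange with pinacol gives the stable boronate.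

Step 12
Reactants: 19 [(1E)-but-1-en-3-yn-1-yl]benzene; 22 2-[(1Z)-2-bromobut-1-en-1-yl]-4,4,5,5-tetramethyl-1,3,2-dioxaborolane
Product: 24 2-[(1Z,3E,5E)-2-ethyl-4-methyl-6-phenylhexa-1,3,5-trien-1-yl]-4,4,5,5-tetramethyl-1,3,2-dioxaborolane, via dienylalane 23 (not isolated)
Conditions: Me3Al (2 equiv), Cp2ZrCl2 (0.2 equiv), CH2Cl2, 23 °C; then 22, ZnBr2 (0.2 equiv), Pd(PPh3)4 (5 mol %), THF, 23 °C
Reagents that add atoms: trimethylaluminium, C[Al](C)C
Why: Zirconium-catalysed syn methylalumination (carboalumination) of the terminal alkyne gives the (E)-2-methyldienylalane 23. Palladium-catalysed Negishi coupling at the C–Br bond, with the zinc salt as co-catalyst, proceeds with retention and leaves the C–B bond untouched.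

Step 13
Reactants: 24 2-[(1Z,3E,5E)-2-ethyl-4-methyl-6-phenylhexa-1,3,5-trien-1-yl]-4,4,5,5-tetramethyl-1,3,2-dioxaborolane
Product: 25 [(1E,3E,5Z)-5-ethyl-6-iodo-3-methylhexa-1,3,5-trien-1-yl]benzene
Conditions: NaOH (aq), THF, 0 °C; then I2
Reagents that add atoms: iodine, II
Why: Iodinolysis of an alkenylboronate through its hydroxyboronate (base first, then iodine) replaces boron by iodine with retention of alkene geometry.

Step 14
Reactants: 25 [(1E,3E,5Z)-5-ethyl-6-iodo-3-methylhexa-1,3,5-trien-1-yl]benzene; 17 tert-butyl 2-[(1R,4R,5S)-5-acetyl-2-ethyl-4-methylcyclopent-2-en-1-yl]acetate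
Product: 28 tert-butyl 2-[(1R,4R,5S)-2-ethyl-5-[(2R,3Z,5E,7E)-4-ethyl-2-hydroxy-6-methyl-8-phenylocta-3,5,7-trien-2-yl]-4-methylcyclopent-2-en-1-yl]acetate, via trienyllithium 26 (not isolated), via trienylcerium dichloride 27 (not isolated)
Conditions: t-BuLi (2.0 equiv), Et2O, −78 °C; CeCl3, THF, −78 °C; then 17, −78 → −40 °C; aq. NH4Cl
Reagents that add atoms: none
Why: Iodine–lithium exchange with retention and transmetalation to the organocerium reagent give a non-basic nucleophile that adds 1,2 to the enolisable methyl ketone and spares the tert-butyl ester. The new carbinol centre is set by substrate control: approach anti to the ring branch that carries the acetate arm (open transition-state model) places the trienyl group trans to the C7a hydrogen, which is the (2R) epimer.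

Step 15
Reactants: 28 tert-butyl 2-[(1R,4R,5S)-2-ethyl-5-[(2R,3Z,5E,7E)-4-ethyl-2-hydroxy-6-methyl-8-phenylocta-3,5,7-trien-2-yl]-4-methylcyclopent-2-en-1-yl]acetate
Product: 29 (1R,4aR,7R,7aS)-5-ethyl-1-[(1Z,3E,5E)-2-ethyl-4-methyl-6-phenylhexa-1,3,5-trien-1-yl]-1,7-dimethyl-4,4a,7,7a-tetrahydrocyclopenta[c]pyran-3(1H)-one
Conditions: t-BuOK (0.1 equiv), THF, 23 °C
Reagents that add atoms: none
Why: Alkoxide-catalysed intramolecular transesterification (lactonisation) of the tertiary alkoxide onto the unhindered CH2CO2t-Bu group; six-membered ring formation and release of tert-butanol drive it, and basic conditions avoid ionising the tertiary trienylic carbinol.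

Step 16
Reactants: 29 (1R,4aR,7R,7aS)-5-ethyl-1-[(1Z,3E,5E)-2-ethyl-4-methyl-6-phenylhexa-1,3,5-trien-1-yl]-1,7-dimethyl-4,4a,7,7a-tetrahydrocyclopenta[c]pyran-3(1H)-one
Product: 32 (1R,3aS,4S,5S,7aS)-3,5-diethyl-1,7-dimethyl-5-[(1E,3E)-2-methyl-4-phenylbuta-1,3-dien-1-yl]-3a,4,5,7a-tetrahydro-1H-indene-4-carboxylic acid, via silyl ketene acetal 30 (not isolated), via trimethylsilyl ester 31 (not isolated)
Conditions: LiN(i-Pr)2, TMSCl–Et3N, THF, −78 → 23 °C; then toluene, 100 °C; aq. citric acid
Reagents that add atoms: none
Why: Ireland–Claisen (ester-enolate Claisen) rearrangement of a 6-alkenyl δ-lactone as its silyl ketene acetal contracts the ring through a boat-like array. The axial trienyl group reaches C4 only on the face syn to H3a, so chirality passes from C7 to C5, the Z alkene placing the dienyl group pseudo-axial and ethyl pseudo-equatorial, while C6=C7 forms in the new ring. C4 emerges with the carboxyl axial, which is why the methyl group is introduced afterwards.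

Step 17
Reactants: 32 (1R,3aS,4S,5S,7aS)-3,5-diethyl-1,7-dimethyl-5-[(1E,3E)-2-methyl-4-phenylbuta-1,3-dien-1-yl]-3a,4,5,7a-tetrahydro-1H-indene-4-carboxylic acid
Product: 34 (1R,3aR,4R,5S,7aS)-3,5-diethyl-1,4,7-trimethyl-5-[(1E,3E)-2-methyl-4-phenylbuta-1,3-dien-1-yl]-3a,4,5,7a-tetrahydro-1H-indene-4-carboxylic acid, via dilithium enediolate 33 (not isolated)
Conditions: LiN(i-Pr)2 (2.5 equiv), THF–DMPU, 0 → 23 °C; MeI, −78 → 0 °C; dilute HCl, 0 °C
Reagents that add atoms: iodomethane, CI
Why: Alkylation of a carboxylic acid dianion; the planar C4 enediolate should be attacked by iodomethane anti to the pseudo-axial dienyl group on the adjacent quaternary C5, because the equatorial approach would pass between both C5 substituents. This gives axial methyl and equatorial carboxyl, the (4R) configuration.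

Compound list

1 | prop-2-yn-1-ol | C#CCO | starting material
2 | trichloroacetonitrile | N#CC(Cl)(Cl)Cl | starting material
3 | prop-2-yn-1-yl 2,2,2-trichloroacetimidate | C#CCOC(=N)C(Cl)(Cl)Cl | intermediate
4 | (2S)-but-3-en-2-ol | C=C[C@H](C)O | starting material
5 | tert-butyl but-3-enoate | C=CCC(=O)OC(C)(C)C | starting material
6 | tert-butyl (3E,5S)-5-hydroxyhex-3-enoate | C[C@H](O)/C=C/CC(=O)OC(C)(C)C | intermediate
7 | tert-butyl (3E,5S)-5-(prop-2-yn-1-yloxy)hex-3-enoate | C#CCO[C@@H](C)/C=C/CC(=O)OC(C)(C)C | intermediate
8 | hexacarbonyl(μ-alkyne)dicobalt complex of 7 (both alkyne carbons bridging the Co–Co bond) | O=C(OC(C)(C)C)C/C=C/[C@H](C)OCC12[Co]3(=C=O)(=C=O)(=C=O)[Co]1(=C=O)(=C=O)(=C=O)C23 | intermediate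
9 | tert-butyl 2-[(1S,6R,6aR)-1-methyl-5-oxo-3,5,6,6a-tetrahydro-1H-cyclopenta[c]furan-6-yl]acetate | O=C1C=C2CO[C@@H](C)[C@@H]2[C@H]1CC(=O)OC(C)(C)C | intermediate
10 | tert-butyl 2-[(1R,5R)-5-[(1S)-1-hydroxyethyl]-4-methylidene-2-oxocyclopentyl]acetate | O=C1CC(=C)[C@H]([C@H](C)O)[C@H]1CC(=O)OC(C)(C)C | intermediate
11 | tert-butyl 2-[(1R,5R)-5-[(1S)-1-hydroxyethyl]-4-methyl-2-oxocyclopent-3-en-1-yl]acetate | O=C1C=C(C)[C@H]([C@H](C)O)[C@H]1CC(=O)OC(C)(C)C | intermediate
12 | tert-butyl 2-[(1R,5R)-4-methyl-2-oxo-5-[(1S)-1-(triethylsilyloxy)ethyl]cyclopent-3-en-1-yl]acetate | O=C1C=C(C)[C@H]([C@H](C)O[Si](CC)(CC)CC)[C@H]1CC(=O)OC(C)(C)C | intermediate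
13 | lithium (3S,4S,5R)-5-(2-tert-butoxy-2-oxoethyl)-3-methyl-4-[(1S)-1-(triethylsilyloxy)ethyl]cyclopent-1-en-1-olate | [Li]OC1=C[C@@H](C)[C@H]([C@H](C)O[Si](CC)(CC)CC)[C@H]1CC(=O)OC(C)(C)C | intermediate
14 | tert-butyl 2-[(1R,4S,5S)-4-methyl-5-[(1S)-1-(triethylsilyloxy)ethyl]-2-(trifluoromethylsulfonyloxy)cyclopent-2-en-1-yl]acetate | O=S(=O)(OC1=C[C@@H](C)[C@H]([C@H](C)O[Si](CC)(CC)CC)[C@H]1CC(=O)OC(C)(C)C)C(F)(F)F | intermediate
15 | tert-butyl 2-[(1R,4R,5S)-2-ethyl-4-methyl-5-[(1S)-1-(triethylsilyloxy)ethyl]cyclopent-2-en-1-yl]acetate | CCC1=C[C@@H](C)[C@H]([C@H](C)O[Si](CC)(CC)CC)[C@H]1CC(=O)OC(C)(C)C | intermediate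
16 | tert-butyl 2-[(1R,4R,5S)-2-ethyl-5-[(1S)-1-hydroxyethyl]-4-methylcyclopent-2-en-1-yl]acetate | CCC1=C[C@@H](C)[C@H]([C@H](C)O)[C@H]1CC(=O)OC(C)(C)C | intermediate
17 | tert-butyl 2-[(1R,4R,5S)-5-acetyl-2-ethyl-4-methylcyclopent-2-en-1-yl]acetate | CCC1=C[C@@H](C)[C@H](C(C)=O)[C@H]1CC(=O)OC(C)(C)C | intermediate
18 | (2E)-3-phenylprop-2-enal | O=C/C=C/c1ccccc1 | starting material
19 | [(1E)-but-1-en-3-yn-1-yl]benzene | C#C/C=C/c1ccccc1 | intermediate
20 | but-1-yne | CCC#C | starting material
21 | dibromo[(1Z)-2-bromobut-1-en-1-yl]borane | CC/C(Br)=C/B(Br)Br | intermediate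
22 | 2-[(1Z)-2-bromobut-1-en-1-yl]-4,4,5,5-tetramethyl-1,3,2-dioxaborolane | CC/C(Br)=C/B1OC(C)(C)C(C)(C)O1 | intermediate
23 | dimethyl[(1E,3E)-2-methyl-4-phenylbuta-1,3-dien-1-yl]alumane | C[Al](C)/C=C(C)/C=C/c1ccccc1 | intermediate
24 | 2-[(1Z,3E,5E)-2-ethyl-4-methyl-6-phenylhexa-1,3,5-trien-1-yl]-4,4,5,5-tetramethyl-1,3,2-dioxaborolane | CC1(C)OB(/C=C(CC)\C=C(C)\C=C\c2ccccc2)OC1(C)C | intermediate
25 | [(1E,3E,5Z)-5-ethyl-6-iodo-3-methylhexa-1,3,5-trien-1-yl]benzene | I/C=C(CC)\C=C(C)\C=C\c1ccccc1 | intermediate
26 | [(1Z,3E,5E)-2-ethyl-4-methyl-6-phenylhexa-1,3,5-trien-1-yl]lithium | [Li]/C=C(CC)\C=C(C)\C=C\c1ccccc1 | intermediate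
27 | dichloro[(1Z,3E,5E)-2-ethyl-4-methyl-6-phenylhexa-1,3,5-trien-1-yl]cerium | Cl[Ce](Cl)/C=C(CC)\C=C(C)\C=C\c1ccccc1 | intermediate
28 | tert-butyl 2-[(1R,4R,5S)-2-ethyl-5-[(2R,3Z,5E,7E)-4-ethyl-2-hydroxy-6-methyl-8-phenylocta-3,5,7-trien-2-yl]-4-methylcyclopent-2-en-1-yl]acetate | CCC1=C[C@@H](C)[C@H]([C@@](C)(O)/C=C(CC)\C=C(C)\C=C\c2ccccc2)[C@H]1CC(=O)OC(C)(C)C | intermediate
29 | (1R,4aR,7R,7aS)-5-ethyl-1-[(1Z,3E,5E)-2-ethyl-4-methyl-6-phenylhexa-1,3,5-trien-1-yl]-1,7-dimethyl-4,4a,7,7a-tetrahydrocyclopenta[c]pyran-3(1H)-one | CCC1=C[C@@H](C)[C@H]2[C@H]1CC(=O)O[C@@]2(C)/C=C(CC)\C=C(C)\C=C\c3ccccc3 | intermediate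
30 | (1R,4aS,7R,7aS)-5-ethyl-1-[(1Z,3E,5E)-2-ethyl-4-methyl-6-phenylhexa-1,3,5-trien-1-yl]-1,7-dimethyl-3-(trimethylsilyloxy)-1,4a,7,7a-tetrahydrocyclopenta[c]pyran (silyl ketene acetal of 29) | CCC1=C[C@@H](C)[C@H]2[C@H]1C=C(O[Si](C)(C)C)O[C@@]2(C)/C=C(CC)\C=C(C)\C=C\c3ccccc3 | intermediate
31 | trimethylsilyl (1R,3aS,4S,5S,7aS)-3,5-diethyl-1,7-dimethyl-5-[(1E,3E)-2-methyl-4-phenylbuta-1,3-dien-1-yl]-3a,4,5,7a-tetrahydro-1H-indene-4-carboxylate | CCC1=C[C@@H](C)[C@@H]2C(C)=C[C@@](/C=C(C)/C=C/c3ccccc3)(CC)[C@@H](C(=O)O[Si](C)(C)C)[C@@H]12 | intermediate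
32 | (1R,3aS,4S,5S,7aS)-3,5-diethyl-1,7-dimethyl-5-[(1E,3E)-2-methyl-4-phenylbuta-1,3-dien-1-yl]-3a,4,5,7a-tetrahydro-1H-indene-4-carboxylic acid (carboxyl trans to H3a) | CCC1=C[C@@H](C)[C@@H]2C(C)=C[C@@](/C=C(C)/C=C/c3ccccc3)(CC)[C@@H](C(=O)O)[C@@H]12 | intermediate
33 | dilithium enediolate of 32 (C4=C(OLi)2; other centres as in 32) | CCC1=C[C@@H](C)[C@@H]2C(C)=C[C@@](/C=C(C)/C=C/c3ccccc3)(CC)C(=C(O[Li])O[Li])[C@@H]12 | intermediate
34 | (1R,3aR,4R,5S,7aS)-3,5-diethyl-1,4,7-trimethyl-5-[(1E,3E)-2-methyl-4-phenylbuta-1,3-dien-1-yl]-3a,4,5,7a-tetrahydro-1H-indene-4-carboxylic acid | CCC1=C[C@@H](C)[C@@H]2C(C)=C[C@@](/C=C(C)/C=C/c3ccccc3)(CC)[C@](C)(C(=O)O)[C@@H]12 | target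

Total: 17 steps. Longest linear sequence: 12 steps (4 and 5 to 34 through steps 2–9 and 14–17; the trienyl iodide 25 takes 4 steps, the imidate 3 one).

Least certain steps

**Step 4 (key step).** The internal, 1,2-disubstituted alkene inserts more slowly than a terminal one, so decomplexation, migration of the β,γ-alkene into conjugation with the ester, or reductive loss of the propargylic oxygen may compete. With an unsubstituted alkyne, facial control by a single tether methyl may also be incomplete. The fallback sets out from 4 and returns at 9. O-Propargylation of 4 (NaH, propargyl bromide) gives (S)-3-(prop-2-yn-1-yloxy)but-1-ene F1, whose terminal alkene is the standard substrate of the cobalt-mediated cycloaddition. The adduct (1S,6aR)-1-methyl-6,6a-dihydro-1H-cyclopenta[c]furan-5(3H)-one F2 is deprotonated at C6 under kinetic conditions (LiN(i-Pr)2, THF, −78 °C) and alkylated with tert-butyl bromoacetate on the convex face. The acetate arm then sits trans to the tetrahydrofuran carbon, as in 9.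

**Step 14.** The hindered Z-alkenylmetal may enolise the methyl ketone instead of adding to it. Discrimination between the two ring branches flanking the acetyl group may also be too small, so that both carbinol epimers form; only the epimer with the trienyl group trans to H7a rearranges to the required C5 configuration. The fallback sets out from 25 and 17 and returns at 28, replacing substrate control by reagent control. The trienyllithium 26 is transmetalated with ZnBr2 to bromo[(1Z,3E,5E)-2-ethyl-4-methyl-6-phenylhexa-1,3,5-trien-1-yl]zinc F3. This is added to 17 in the presence of Ti(Oi-Pr)4 and a chiral bis(sulfonamide) diol ligand, the known titanium-catalysed asymmetric alkenylzinc addition to ketones, with the ligand enantiomer chosen for the (2R) carbinol.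

**Step 16.** The boat-like array must narrow the C3a–C7a torsion that the trans-fused cyclopentene holds open, which raises the barrier. At the higher temperature then needed, heterolysis of the tertiary, extensively conjugated C7–O bond (loss of chirality transfer, elimination) and a 1,5-hydrogen shift in the Z-diene may compete. The fallback sets out from 28 and returns at 32, closing the ring by a stepwise ionic alkylation. Double deprotonation and silylation (LiN(i-Pr)2, TMSCl) give the tert-butyl trimethylsilyl ketene acetal with a trimethylsilyl ether at the tertiary carbinol F4. Catalytic TMSOTf at −78 °C ionises the allylic silyl ether, and the ketene acetal captures the cation at C5 to give tert-butyl 3,5-diethyl-1,7-dimethyl-5-[(1E,3E)-2-methyl-4-phenylbuta-1,3-dien-1-yl]-3a,4,5,7a-tetrahydro-1H-indene-4-carboxylate F5. The ester is cleaved with TMSOTf and 2,6-lutidine to give 32. The C5 configuration then rests on the conformational preference of the cyclisation and would have to be checked.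

**Step 17.** Methylation may occur on the wrong face (equatorial approach, syn to H3a), or enolisation of the hindered carboxylate may be slow enough for O-methylation to take over. The fallback sets out from 32 and returns at 34. It exchanges the roles of the two C4 substituents, so that an electrophile entering on the H3a face becomes the carboxyl group. The sequence is:

- The enediolate 33 is acylated with methyl chloroformate to the malonic half ester F6 (ester on the H3a face).
- The free acid is activated with ethyl chloroformate and Et3N as the mixed carbonic anhydride F7.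
- F7 is reduced with NaBH4 to the hydroxymethyl ester F8.
- F8 is converted (I2, PPh3, imidazole) into the iodomethyl ester F9.
- F9 is reduced with Bu3SnH to the methyl ester of 34, F10.
- F10 is demethylated with LiI in pyridine to give 34.

## Further compounds

F1 | step 4 | (S)-3-(prop-2-yn-1-yloxy)but-1-ene | C#CCO[C@@H](C)C=C
F2 | step 4 | (1S,6aR)-1-methyl-6,6a-dihydro-1H-cyclopenta[c]furan-5(3H)-one | O=C1C=C2CO[C@@H](C)[C@@H]2C1
F3 | step 14 | bromo[(1Z,3E,5E)-2-ethyl-4-methyl-6-phenylhexa-1,3,5-trien-1-yl]zinc | Br[Zn]/C=C(CC)\C=C(C)\C=C\c1ccccc1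
F4 | step 16 | tert-butyl trimethylsilyl ketene acetal of 28 with the tertiary carbinol as trimethylsilyl ether | CCC1=C[C@@H](C)[C@H]([C@@](C)(O[Si](C)(C)C)/C=C(CC)\C=C(C)\C=C\c2ccccc2)[C@H]1C=C(O[Si](C)(C)C)OC(C)(C)C
F5 | step 16 | tert-butyl (1R,5S,7aS)-3,5-diethyl-1,7-dimethyl-5-[(1E,3E)-2-methyl-4-phenylbuta-1,3-dien-1-yl]-3a,4,5,7a-tetrahydro-1H-indene-4-carboxylate (ring fusion as in 32, C4 epimers) | CCC1=C[C@@H](C)[C@@H]2C(C)=C[C@@](/C=C(C)/C=C/c3ccccc3)(CC)C(C(=O)OC(C)(C)C)[C@@H]12
F6 | step 17 | 3,5-diethyl-4-(methoxycarbonyl)-1,7-dimethyl-5-[(1E,3E)-2-methyl-4-phenylbuta-1,3-dien-1-yl]-3a,4,5,7a-tetrahydro-1H-indene-4-carboxylic acid (ester cis to H3a, other centres as in 34) | CCC1=C[C@@H](C)[C@@H]2C(C)=C[C@@](/C=C(C)/C=C/c3ccccc3)(CC)[C@@](C(=O)OC)(C(=O)O)[C@@H]12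
F7 | step 17 | mixed ethyl carbonic anhydride of F6 | CCC1=C[C@@H](C)[C@@H]2C(C)=C[C@@](/C=C(C)/C=C/c3ccccc3)(CC)[C@@](C(=O)OC)(C(=O)OC(=O)OCC)[C@@H]12
F8 | step 17 | methyl 3,5-diethyl-4-(hydroxymethyl)-1,7-dimethyl-5-[(1E,3E)-2-methyl-4-phenylbuta-1,3-dien-1-yl]-3a,4,5,7a-tetrahydro-1H-indene-4-carboxylate (hydroxymethyl trans to H3a) | CCC1=C[C@@H](C)[C@@H]2C(C)=C[C@@](/C=C(C)/C=C/c3ccccc3)(CC)[C@@](C(=O)OC)(CO)[C@@H]12
F9 | step 17 | methyl 3,5-diethyl-4-(iodomethyl)-1,7-dimethyl-5-[(1E,3E)-2-methyl-4-phenylbuta-1,3-dien-1-yl]-3a,4,5,7a-tetrahydro-1H-indene-4-carboxylate (iodomethyl trans to H3a) | CCC1=C[C@@H](C)[C@@H]2C(C)=C[C@@](/C=C(C)/C=C/c3ccccc3)(CC)[C@@](C(=O)OC)(CI)[C@@H]12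
F10 | step 17 | methyl (1R,3aR,4R,5S,7aS)-3,5-diethyl-1,4,7-trimethyl-5-[(1E,3E)-2-methyl-4-phenylbuta-1,3-dien-1-yl]-3a,4,5,7a-tetrahydro-1H-indene-4-carboxylate | CCC1=C[C@@H](C)[C@@H]2C(C)=C[C@@](/C=C(C)/C=C/c3ccccc3)(CC)[C@](C)(C(=O)OC)[C@@H]12
A1 | alternative 1 | cyclobutanone diethyl acetal photoadduct, cis-fused across C4–C5 of the 6-oxo-hexahydroindene | CCC1=C[C@@H](C)[C@@H]2[C@@H](C)C(=O)[C@]3(CC)CC(OCC)(OCC)[C@]3(C)[C@@H]12
A2 | alternative 2 | trans-disubstituted cuprate–aldol adduct of the C4 prolinol-ether amide cyclohexenone | O=C1C=C(CC)[C@](C)(C(=O)N2CCC[C@@H]2COC)[C@@H](C(CC)=C)[C@@H]1[C@@H](C)O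
A3 | alternative 3 | trans-fused bicyclic silyl ether with C4 methyl ester and C5 (4-methoxybenzyloxy)methyl group | C[C@@H]1C[C@H](O[Si](C)(C)C(C)(C)C)[C@H]2[C@H]1C(C)=C[C@@](COCc3ccc(OC)cc3)(CC)[C@]2(C)C(=O)OC
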